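## The problem

Compound 40 is a C25 terpenoid alcohol built on a fourteen-membered carbocycle (ring atoms C1 to C14, numbered from the stereocentre). C1 is the only stereocentre (R) and carries a 6-methylhepta-1,5-dien-2-yl group whose 1,1-disubstituted alkene is C15=C16. Three trisubstituted ring alkenes need defined geometry: C3=C4 with the hydroxymethyl group on C4 cis to C2, (E)-C7=C8 and (Z)-C11=C12, the last two bearing methyl groups on C8 and C12. Because C1 is alone in a flexible macrocycle, nothing in the molecule can relay chirality to it; its configuration must come from a reagent, ideally in the event that makes the ring. Direct closure of a fourteen-membered carbocycle costs entropy and invites oligomers, so it helps to pay that cost in an easier step. The molecule is a set of isolated, electron-rich alkenes with an allylic alcohol, so strong acid (transannular cation–olefin reactions), electrophilic oxidants and dissolving metals are excluded, and open-chain precursors contain a 1,4-diene whose doubly allylic CH2 is sensitive to base. The enabling feature is that C1 is an allylic methine bonded to C14 and to C15=C16: the array C14–C1–C15=C16 is what a Claisen rearrangement leaves if C14 temporarily bears a carboxyl carbon (called C17 below).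

## Retrosynthesis

**Hydroxyl and C17.** Target 40 is traced to its TBDPS ether 39 and then to acid 37, in which C14 carries the extra carboxyl C17. No skeletal bond is cut; one carbon is added so that 37 is a γ,δ-unsaturated acid. The forward reactions are a radical decarboxylation, which also erases the C14 centre, and a fluoride desilylation. TBDPS is chosen because it is inert to the boron Lewis acid of the key step.

**C1–C14 (key disconnection).** A retro-[3,3] shift on 37 cuts C1–C14 and joins the C17 carboxyl oxygen to C16, giving the 18-membered lactone 35 with an (E)-C1=C15 alkene. Other cuts of the ring (C2–C3, C9–C10, C3=C4) would leave C1 to be set in an open chain by a separate asymmetric step. This cut removes both stereocentres at once: 35 is achiral, and only alkene geometry remains to be controlled. The forward reaction must choose one face of an ester enolate under reagent control.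

**Lactone C–O.** Lactone 35 opens to hydroxy acid 33, an easy macrolactonisation in the forward sense. Acid 33 comes from PMB ether 32, which comes from sulfonyl acid 31 and its ethyl ester 30. These are functional-group changes only; the ester is hydrolysed before the hydride step so that C17 survives it.

**C9–C10.** Ester 30 is cut between the two allylic carbons C9 and C10 into sulfone 28 (C10 to C14 plus C17) and allylic bromide 20 (the rest). The sulfonyl group is put on C10 rather than C9 so that its reductive removal passes through an allyl unit with one secondary terminus (C10) and one fully substituted terminus (C12), which keeps C11=C12 in place. A cut at C5–C6 would need a stereodefined 2-alkylidene-1,3-diol derivative and was rejected. The forward step is a sulfone-carbanion alkylation that must tolerate the ester.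

**C12–C13.** Sulfone 28 comes from bromide 27 and alcohol 26. Alcohol 26 is cut at the sp2–sp3 bond C12–C13 into (Z)-iodide 23 and the zinc homoenolate 25 of ester 24. Iodide 23 comes from but-2-yn-1-ol 21 by hydroxyl-directed hydroalumination, which fixes the (Z)-C11=C12 geometry.

**C2–C3.** Bromide 20 comes from alcohol 19 and its TBS ether 18. Triene 18 is cut between the alkenyl carbon C3 and the allylic carbon C2 into alkenyl iodide 8 and allylic bromide 15. This is preferred to a Wittig reaction at C1=C15, which would pass through a β,γ-unsaturated aldehyde prone to conjugation. The forward coupling must retain both alkene geometries and bond at the primary allyl terminus.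

**C4–C5 and C3–I.** Iodide 8 is the TBDPS ether of alcohol 7. Alcohol 7 comes from propargyl alcohol 4 and Grignard reagent 5 by anti-carbomagnesiation and iodinolysis, which places iodine (later C2) cis to the hydroxymethyl group. Reagent 5 comes from bromide 3, made from alcohol 2 by silylation and from commercial bromide 1 by allylic oxidation, which supplies C9 with the (E)-C7=C8 geometry.

**C15–side chain.** Bromide 15 comes from alcohol 14, which is cut at the sp2–sp3 bond between C15 and the side chain into (Z)-iodide 12 and the zinc reagent 13 of bromide 1. Iodide 12 comes from mono-PMB ether 10 of but-2-yne-1,4-diol 9 by the same hydroalumination–iodination; retention in the coupling gives the (E)-C1=C15 alkene the key step requires.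

## Roads not taken

Alternative 1: The ring would be cut at both C1–C14 and C2–C3. A vinyl "ate" complex, made from a C14 pinacol boronate on the chain and vinyllithium, would react with an alkenylpalladium generated at C3 of the same chain (Pd(OAc)2, chiral MandyPhos ligand). C14 migrates from boron to C1 as C2 bonds to C3, closing the ring to boronate A1; a Zweifel alkenylation would then attach the side chain at C1.
- Merits: chirality comes from a catalyst, two C–C bonds form at once, the side chain is added last, and no carbon has to be excised.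
- Weak points: this coupling is established as an intermolecular three-component union. Here the metallate shift would have to close a fourteen-membered ring at high dilution while an anionic boronate and a hindered trisubstituted (Z)-bromoalkene sit on one chain. Direct vinyl transfer, oligomerisation and halide inhibition all compete, ligand control in a macrocyclic transition state is untested, and the Zweifel step exposes three trisubstituted alkenes to iodine.
- Comparison: in step count and in catalytic use of chirality this road is better. The chosen plan offers instead a ring-forming event that is unimolecular, cannot oligomerise and has precedent for macrolactones, at the price of a stoichiometric (recoverable) chiral boron reagent and two steps to remove C17.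

Alternative 2: The ring would be cut at C3=C4. A bis(2,2,2-trifluoroethyl) phosphonoester carbanion at C4 (KN(SiMe3)2, 18-crown-6, high dilution) would condense with a C3 aldehyde on the same chain (Still–Gennari olefination), giving enoate A2, whose ester is reduced to the hydroxymethyl group.
- Merits: the ring and the most awkward alkene are made together, the reagent is designed to put the ester cis to C2, and no protecting group is needed at that position.
- Weak points: C1 must already be present, enantiopure, in the open chain, so a separate asymmetric step is needed. α-Alkylated phosphonoesters give trisubstituted enoates with less reliable geometry, and in a macrocyclisation ring strain rather than the reagent tends to decide E or Z. The closure is a bimolecular-type condensation competing with dimerisation, with an enolisable aldehyde under strong base.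
- Comparison: the endgame is shorter than the chosen one. Against that, the chosen plan fixes every alkene geometry in open-chain reactions of known selectivity and carries no stereocentre until the ring-forming step.

Alternative 3: The ring would be cut at C9–C10. The carbanion of an (E)-allylic phenyl sulfone at C9 (KN(SiMe3)2, high dilution) would displace a (Z)-allylic bromide at C10 on the same chain, giving sulfone A3 as a C9 epimer mixture; reductive desulfonylation and desilylation finish the synthesis.
- Merits: this is the classical closure for rings of this size, the alkylation is fast and strongly driven, and no carbon is added and removed.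
- Weak points: C1 again has to be set beforehand in an acyclic intermediate. The sulfone ends up on C9, next to the methyl-bearing C8, so the allyl intermediate of reductive removal has two secondary termini (C9 and C7) and the C7=C8 alkene can migrate. Dissolving-metal alternatives endanger the other alkenes.
- Comparison: as a ring closure it is at least as direct as the chosen sequence. The chosen plan uses the same sulfone chemistry intermolecularly with the sulfonyl group on C10, where removal is regiochemically unambiguous, and it merges enantiocontrol with ring formation, which this road cannot.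

Key step: step 21

Assumption: the (S,S)-configured bromoborane is taken, from the accepted facial model for this reagent class, to give (1S,14S)-37 (R at C1 after decarboxylation); the sense has not been derived independently, and if it proves opposite the equally available (R,R)-reagent is used with no other change.

## Route

Step 1
Reactants: 1 5-bromo-2-methylpent-2-ene
Product: 2 (2E)-5-bromo-2-methylpent-2-en-1-ol
Conditions: SeO2 (cat.), t-BuOOH, salicylic acid (cat.), CH2Cl2, rt
Reagents that add atoms: selenium dioxide O=[Se]=O; tert-butyl hydroperoxide CC(C)(C)OO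
Why: Riley allylic oxidation (ene reaction then [2,3]-shift) hydroxylates the methyl group trans to the chain of a gem-dimethyl trisubstituted alkene, so C9 is introduced with the (E)-C7=C8 geometry; the primary bromide is inert.

Step 2
Reactants: 2 (2E)-5-bromo-2-methylpent-2-en-1-ol
Product: 3 tert-butyl{[(2E)-5-bromo-2-methylpent-2-en-1-yl]oxy}dimethylsilane
Conditions: TBSCl, imidazole, CH2Cl2, 0 °C to rt
Reagents that add atoms: tert-butyldimethylsilyl chloride CC(C)(C)[Si](C)(C)Cl
Why: Routine silylation of a primary allylic alcohol; the TBS ether tolerates magnesium insertion and organolithium reagents and can later be removed in the presence of TBDPS.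

Step 3
Reactants: 3 tert-butyl{[(2E)-5-bromo-2-methylpent-2-en-1-yl]oxy}dimethylsilane; 4 propargyl alcohol
Product: 7 (2Z)-2-[(3E)-5-{[tert-butyl(dimethyl)silyl]oxy}-4-methylpent-3-en-1-yl]-3-iodoprop-2-en-1-ol, via Grignard reagent 5 (not isolated), via alkenylmagnesium chelate 6 (not isolated)
Conditions: 3, Mg, THF, 40 °C; then 4, CuI (cat.), THF, −10 °C to rt; then I2, −78 to 0 °C
Reagents that add atoms: iodine [I][I]
Why: Copper-catalysed anti-carbomagnesiation of propargyl alcohol: the alkoxide directs the alkyl group to the internal carbon (C4) and magnesium to the terminal carbon (C3) in a five-membered chelate cis to CH2O, and iodinolysis with retention leaves iodine (later C2) cis to the hydroxymethyl group; 5 is used in excess because one equivalent is consumed by the O–H.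

Step 4
Reactants: 7 (2Z)-2-[(3E)-5-{[tert-butyl(dimethyl)silyl]oxy}-4-methylpent-3-en-1-yl]-3-iodoprop-2-en-1-ol
Product: 8 tert-butyl{[(2Z)-2-[(3E)-5-{[tert-butyl(dimethyl)silyl]oxy}-4-methylpent-3-en-1-yl]-3-iodoprop-2-en-1-yl]oxy}diphenylsilane
Conditions: TBDPSCl, imidazole, DMF, rt
Reagents that add atoms: tert-butyldiphenylsilyl chloride CC(C)(C)[Si](Cl)(c1ccccc1)c1ccccc1
Why: Standard silylation; TBDPS is the group that must survive acid methanolysis, DDQ, hydride and the boron Lewis acid up to the last step.

Step 5
Reactants: 9 but-2-yne-1,4-diol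
Product: 10 4-[(4-methoxybenzyl)oxy]but-2-yn-1-ol
Conditions: NaH (1 equiv), PMBCl, Bu4NI (cat.), THF/DMF, 0 °C to rt, diol in excess
Reagents that add atoms: 4-methoxybenzyl chloride COc1ccc(CCl)cc1
Why: Williamson etherification; excess of the cheap symmetric diol makes the mono-ether the main product and differentiates the future C16 oxygen from C2.

Step 6
Reactants: 10 4-[(4-methoxybenzyl)oxy]but-2-yn-1-ol
Product: 12 (2Z)-3-iodo-4-[(4-methoxybenzyl)oxy]but-2-en-1-ol, via cyclic alkenylaluminate 11 (not isolated)
Conditions: NaAlH2(OCH2CH2OCH3)2, THF, 0 °C to rt; then I2, −78 to 0 °C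
Reagents that add atoms: iodine [I][I]
Why: Hydroxyl-directed trans-hydroalumination delivers hydride to the carbon next to the free carbinol (C1) and aluminium to C15 in a five-membered alanate; iodinolysis with retention gives the iodide cis to CH2OH, and the low temperature disfavours elimination of the PMB-oxy group.

Step 7
Reactants: 12 (2Z)-3-iodo-4-[(4-methoxybenzyl)oxy]but-2-en-1-ol; 1 5-bromo-2-methylpent-2-ene
Product: 14 (2E)-3-{[(4-methoxybenzyl)oxy]methyl}-7-methylocta-2,6-dien-1-ol, via homoprenylzinc bromide 13 (not isolated)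
Conditions: 1, Zn dust, I2 (cat.), DMA, 80 °C; then 12, Pd(dppf)Cl2 (5 mol%), THF, rt to 40 °C
Reagents that add atoms: none
Why: Negishi sp2–sp3 coupling with retention at the alkenyl carbon places the side chain cis to C2, which is the (E)-C1=C15 geometry; the alkylzinc halide (in excess) tolerates the free hydroxyl and the chelating diphosphine suppresses β-hydride elimination.

Step 8
Reactants: 14 (2E)-3-{[(4-methoxybenzyl)oxy]methyl}-7-methylocta-2,6-dien-1-ol
Product: 15 1-({[(2E)-4-bromo-2-(4-methylpent-3-en-1-yl)but-2-en-1-yl]oxy}methyl)-4-methoxybenzene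
Conditions: CBr4, PPh3, CH2Cl2, −20 to 0 °C
Reagents that add atoms: carbon tetrabromide BrC(Br)(Br)Br
Why: Appel reaction converts the primary allylic alcohol into the bromide under neutral conditions without allylic transposition or loss of geometry.

Step 9
Reactants: 8 tert-butyl{[(2Z)-2-[(3E)-5-{[tert-butyl(dimethyl)silyl]oxy}-4-methylpent-3-en-1-yl]-3-iodoprop-2-en-1-yl]oxy}diphenylsilane; 15 1-({[(2E)-4-bromo-2-(4-methylpent-3-en-1-yl)but-2-en-1-yl]oxy}methyl)-4-methoxybenzene
Product: 18 tert-butyl{[(2E,6Z,9E)-6-{[(tert-butyldiphenylsilyl)oxy]methyl}-11-[(4-methoxybenzyl)oxy]-2-methyl-10-(4-methylpent-3-en-1-yl)undeca-2,6,9-trien-1-yl]oxy}dimethylsilane, via alkenyllithium 16 (not isolated), via alkenylzinc bromide 17 (not isolated)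
Conditions: 8, t-BuLi (2.05 equiv), Et2O, −78 °C; ZnBr2, THF, −78 to 0 °C; then 15, Pd(PPh3)4 (5 mol%), THF, 0 °C to rt
Reagents that add atoms: none
Why: Iodine–lithium exchange and transmetalation to zinc proceed with retention, and Negishi alkenyl–allyl coupling through a π-allylpalladium bonds the alkenyl group to the unsubstituted terminus C2 with retention of both alkene geometries, giving the 1,4-diene without a β,γ-unsaturated carbonyl intermediate; immediate transmetalation in ether at −78 °C is meant to outrun silyl migration.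

Step 10
Reactants: 18 tert-butyl{[(2E,6Z,9E)-6-{[(tert-butyldiphenylsilyl)oxy]methyl}-11-[(4-methoxybenzyl)oxy]-2-methyl-10-(4-methylpent-3-en-1-yl)undeca-2,6,9-trien-1-yl]oxy}dimethylsilane
Product: 19 (2E,6Z,9E)-6-{[(tert-butyldiphenylsilyl)oxy]methyl}-11-[(4-methoxybenzyl)oxy]-2-methyl-10-(4-methylpent-3-en-1-yl)undeca-2,6,9-trien-1-ol
Conditions: PPTS (cat.), MeOH, rt
Reagents that add atoms: none
Why: Acid-catalysed methanolysis cleaves the primary TBS ether much faster than the TBDPS ether, and the PMB ether and alkenes are inert to this weak acid.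

Step 11
Reactants: 19 (2E,6Z,9E)-6-{[(tert-butyldiphenylsilyl)oxy]methyl}-11-[(4-methoxybenzyl)oxy]-2-methyl-10-(4-methylpent-3-en-1-yl)undeca-2,6,9-trien-1-ol
Product: 20 (2E,6Z,9E)-1-bromo-6-{[(tert-butyldiphenylsilyl)oxy]methyl}-11-[(4-methoxybenzyl)oxy]-2-methyl-10-(4-methylpent-3-en-1-yl)undeca-2,6,9-triene
Conditions: CBr4, PPh3, CH2Cl2, −20 to 0 °C
Reagents that add atoms: carbon tetrabromide BrC(Br)(Br)Br
Why: Appel reaction at C9 under neutral conditions; the bromide is used directly in step 16.

Step 12
Reactants: 21 but-2-yn-1-ol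
Product: 23 (2Z)-3-iodobut-2-en-1-ol, via cyclic alkenylaluminate 22 (not isolated)
Conditions: NaAlH2(OCH2CH2OCH3)2, THF, 0 °C to rt; then I2, −78 to 0 °C
Reagents that add atoms: iodine [I][I]
Why: Same hydroxyl-directed trans-hydroalumination and iodinolysis as step 6; iodine ends up on C12 cis to the C10 carbinol.

Step 13
Reactants: 23 (2Z)-3-iodobut-2-en-1-ol; 24 ethyl 3-iodopropanoate
Product: 26 ethyl (4Z)-6-hydroxy-4-methylhex-4-enoate, via zinc homoenolate 25 (not isolated)
Conditions: 24, Zn(Cu), toluene/DMA, 60 °C; then 23, Pd(PPh3)4 (5 mol%), rt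
Reagents that add atoms: none
Why: Negishi coupling of the β-zincio ester with the alkenyl iodide forms C12–C13 with retention, so C13 is cis to C10 ((Z)-C11=C12); the homoenolate does not attack its own ester and tolerates the hydroxyl.

Step 14
Reactants: 26 ethyl (4Z)-6-hydroxy-4-methylhex-4-enoate
Product: 27 ethyl (4Z)-6-bromo-4-methylhex-4-enoate
Conditions: CBr4, PPh3, CH2Cl2, −20 to 0 °C
Reagents that add atoms: carbon tetrabromide BrC(Br)(Br)Br
Why: Appel reaction; the (Z)-allylic bromide forms without isomerisation at low temperature.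

Step 15
Reactants: 27 ethyl (4Z)-6-bromo-4-methylhex-4-enoate
Product: 28 ethyl (4Z)-6-(benzenesulfonyl)-4-methylhex-4-enoate
Conditions: PhSO2Na, DMF, rt
Reagents that add atoms: sodium benzenesulfinate [Na+].[O-]S(=O)c1ccccc1
Why: SN2 S-alkylation of the sulfinate at the primary allylic carbon gives the sulfone with the (Z) geometry intact.

Step 16
Reactants: 28 ethyl (4Z)-6-(benzenesulfonyl)-4-methylhex-4-enoate; 20 (2E,6Z,9E)-1-bromo-6-{[(tert-butyldiphenylsilyl)oxy]methyl}-11-[(4-methoxybenzyl)oxy]-2-methyl-10-(4-methylpent-3-en-1-yl)undeca-2,6,9-triene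
Product: 30 ethyl (4Z,8E,12Z,15E)-6-(benzenesulfonyl)-12-{[(tert-butyldiphenylsilyl)oxy]methyl}-17-[(4-methoxybenzyl)oxy]-4,8-dimethyl-16-(4-methylpent-3-en-1-yl)heptadeca-4,8,12,15-tetraenoate (racemic at the sulfonyl carbon), via sulfonyl carbanion 29 (not isolated)
Conditions: 28, LiN(SiMe3)2 (1.05 equiv), THF, −78 °C; then 20, −78 to −20 °C
Reagents that add atoms: none
Why: The amide base deprotonates only the allylic sulfone, which is far more acidic than the ester α-position, and α-alkylation of the carbanion by the primary allylic bromide forms C9–C10; the carbanion is localised next to sulfur so (Z)-C11=C12 is kept, and the racemic C10 centre disappears in step 18.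

Step 17
Reactants: 30 ethyl (4Z,8E,12Z,15E)-6-(benzenesulfonyl)-12-{[(tert-butyldiphenylsilyl)oxy]methyl}-17-[(4-methoxybenzyl)oxy]-4,8-dimethyl-16-(4-methylpent-3-en-1-yl)heptadeca-4,8,12,15-tetraenoate
Product: 31 (4Z,8E,12Z,15E)-6-(benzenesulfonyl)-12-{[(tert-butyldiphenylsilyl)oxy]methyl}-17-[(4-methoxybenzyl)oxy]-4,8-dimethyl-16-(4-methylpent-3-en-1-yl)heptadeca-4,8,12,15-tetraenoic acid
Conditions: LiOH·H2O, THF/MeOH/H2O, rt; then 1 M HCl to pH 4
Reagents that add atoms: lithium hydroxide [Li+].[OH-]
Why: Saponification is placed before the hydride step so that C17 is a carboxylate, which LiBHEt3 does not reduce at 0 °C; the silyl ether and sulfone tolerate aqueous LiOH at room temperature.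

Step 18
Reactants: 31 (4Z,8E,12Z,15E)-6-(benzenesulfonyl)-12-{[(tert-butyldiphenylsilyl)oxy]methyl}-17-[(4-methoxybenzyl)oxy]-4,8-dimethyl-16-(4-methylpent-3-en-1-yl)heptadeca-4,8,12,15-tetraenoic acid
Product: 32 (4Z,8E,12Z,15E)-12-{[(tert-butyldiphenylsilyl)oxy]methyl}-17-[(4-methoxybenzyl)oxy]-4,8-dimethyl-16-(4-methylpent-3-en-1-yl)heptadeca-4,8,12,15-tetraenoic acid
Conditions: Pd(dppp)Cl2 (5 mol%), LiBHEt3 (4 equiv), THF, 0 °C; then aqueous NH4Cl
Reagents that add atoms: none
Why: Palladium-catalysed hydride reduction of the allylic sulfone: ionisation gives a π-allylpalladium over C10–C12 and hydride is delivered to the less substituted terminus C10, so C11=C12 stays in place and stays (Z), since syn/anti exchange would need σ-bonding at the fully substituted C12; the first equivalent of hydride only deprotonates the acid, and allylic alkyl and silyl ethers do not ionise.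

Step 19
Reactants: 32 (4Z,8E,12Z,15E)-12-{[(tert-butyldiphenylsilyl)oxy]methyl}-17-[(4-methoxybenzyl)oxy]-4,8-dimethyl-16-(4-methylpent-3-en-1-yl)heptadeca-4,8,12,15-tetraenoic acid
Product: 33 (4Z,8E,12Z,15E)-12-{[(tert-butyldiphenylsilyl)oxy]methyl}-17-hydroxy-4,8-dimethyl-16-(4-methylpent-3-en-1-yl)heptadeca-4,8,12,15-tetraenoic acid
Conditions: DDQ, CH2Cl2/pH 7 buffer, 0 °C
Reagents that add atoms: none
Why: Oxidative PMB cleavage (benzylic hydride abstraction, then hydrolysis of the oxocarbenium ion) frees only the C16 hydroxyl; the TBDPS ether, the acid and the non-conjugated alkenes are left alone at 0 °C with short contact.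

Step 20
Reactants: 33 (4Z,8E,12Z,15E)-12-{[(tert-butyldiphenylsilyl)oxy]methyl}-17-hydroxy-4,8-dimethyl-16-(4-methylpent-3-en-1-yl)heptadeca-4,8,12,15-tetraenoic acid
Product: 35 (5Z,9E,13Z,16E)-13-{[(tert-butyldiphenylsilyl)oxy]methyl}-5,9-dimethyl-17-(4-methylpent-3-en-1-yl)oxacyclooctadeca-5,9,13,16-tetraen-2-one, via mixed anhydride 34 (not isolated)
Conditions: 2,4,6-trichlorobenzoyl chloride, Et3N, THF, rt; then slow addition to DMAP, toluene, 80 °C (about 1 mM)
Reagents that add atoms: none
Why: Yamaguchi macrolactonisation: the mixed anhydride acylates DMAP and the primary allylic alcohol closes the unstrained 18-membered ring under high dilution; four rigid trisubstituted alkenes limit the conformational freedom of the chain and there is no stereocentre to lose.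

Step 21
Reactants: 35 (5Z,9E,13Z,16E)-13-{[(tert-butyldiphenylsilyl)oxy]methyl}-5,9-dimethyl-17-(4-methylpent-3-en-1-yl)oxacyclooctadeca-5,9,13,16-tetraen-2-one
Product: 37 (1S,3Z,7E,11Z,14S)-11-{[(tert-butyldiphenylsilyl)oxy]methyl}-3,7-dimethyl-14-(6-methylhepta-1,5-dien-2-yl)cyclotetradeca-3,7,11-triene-1-carboxylic acid, via boron ketene acetal 36 (not isolated)
Conditions: (4S,5S)-2-bromo-1,3-bis{[3,5-bis(trifluoromethyl)phenyl]sulfonyl}-4,5-diphenyl-1,3,2-diazaborolidine (2 equiv, fresh from the (S,S)-bis-sulfonamide and BBr3), Et3N, CH2Cl2, −78 °C; then 4 °C, 48 h; aqueous work-up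
Reagents that add atoms: none
Why: Et3N removes a C14 proton from the boron-coordinated lactone to give O-boron ketene acetal 36, drawn with C13 syn to O–B. A concerted suprafacial [3,3]-sigmatropic shift through a six-atom chair (C14, C17, O, C16, C15, C1) forms C14–C1, breaks C16–O and moves the alkene to C15=C16; hydrolysis of the boron carboxylate gives 37. The closest known reaction type is the Ireland–Claisen rearrangement of allylic ester boron enolates carrying a chiral diazaborolidine, in the variant where the ester is a macrolactone and the shift is a ring contraction. The fourteen-membered ring is therefore not closed from a chain end: it arises by contraction of the 18-membered lactone, the bridge C17–O–C16–C15 leaving the ring so that C17 becomes the carboxyl and C15=C16 the exocyclic alkene. C1 is controlled by the reagent: the C2-symmetric bis-sulfonamide on boron blocks one face of the ketene acetal, the allyl unit docks on the other, and with the (E)-C1=C15 geometry from step 7 the chair converts that choice into one configuration at C1. C14 follows from the chair with both tether ends (C13 and C2) equatorial, giving the 1S,14S pair, and is deleted in step 22. Only enantiofacial selectivity is needed, because the substrate has one ester, one allylic C–O bond and no stereocentre, and the twelve-atom tether C2–C13 lets the chair form without strain. The TBDPS ether is inert to the boron bromide and the low temperature leaves the other alkenes untouched.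

Step 22
Reactants: 37 (1S,3Z,7E,11Z,14S)-11-{[(tert-butyldiphenylsilyl)oxy]methyl}-3,7-dimethyl-14-(6-methylhepta-1,5-dien-2-yl)cyclotetradeca-3,7,11-triene-1-carboxylic acid
Product: 39 tert-butyl{[(1Z,4R,7Z,11E)-7,11-dimethyl-4-(6-methylhepta-1,5-dien-2-yl)cyclotetradeca-1,7,11-trien-1-yl]methoxy}diphenylsilane, via thiohydroxamate ester 38 (not isolated)
Conditions: N-hydroxypyridine-2-thione, DCC, DMAP (cat.), CH2Cl2, 0 °C to rt, dark; then t-BuSH (large excess), hν (tungsten lamp), toluene, rt
Reagents that add atoms: none
Why: Barton decarboxylation: photolysis of the O-acyl thiohydroxamate gives the acyloxy radical, which loses CO2, and the C14 radical is reduced by the thiol in a chain; a high thiol concentration makes hydrogen transfer much faster than cyclisation onto the neighbouring alkenes, and C1 is not involved, so its configuration is kept.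

Step 23
Reactants: 39 tert-butyl{[(1Z,4R,7Z,11E)-7,11-dimethyl-4-(6-methylhepta-1,5-dien-2-yl)cyclotetradeca-1,7,11-trien-1-yl]methoxy}diphenylsilane
Product: 40 [(1Z,4R,7Z,11E)-7,11-dimethyl-4-(6-methylhepta-1,5-dien-2-yl)cyclotetradeca-1,7,11-trien-1-yl]methanol
Conditions: Bu4NF, THF, 0 °C to rt
Reagents that add atoms: none
Why: Fluoride cleaves the Si–O bond under non-acidic conditions that cannot isomerise the alkenes or touch the allylic stereocentre.

## Compound list

1 | 5-bromo-2-methylpent-2-ene | CC(C)=CCCBr | starting material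
2 | (2E)-5-bromo-2-methylpent-2-en-1-ol | BrCC/C=C(\C)CO | intermediate
3 | tert-butyl{[(2E)-5-bromo-2-methylpent-2-en-1-yl]oxy}dimethylsilane | BrCC/C=C(\C)CO[Si](C)(C)C(C)(C)C | intermediate
4 | propargyl alcohol (prop-2-yn-1-ol) | C#CCO | starting material
5 | [(3E)-5-{[tert-butyl(dimethyl)silyl]oxy}-4-methylpent-3-en-1-yl]magnesium bromide (formed in the flask) | Br[Mg]CC/C=C(\C)CO[Si](C)(C)C(C)(C)C | intermediate
6 | bromomagnesium alkoxide of the (Z)-3-(bromomagnesio)prop-2-en-1-ol carrying the side chain of 5 on C2, Mg cis to CH2O (formed in the flask) | Br[Mg]/C=C(\CO[Mg]Br)CC/C=C(\C)CO[Si](C)(C)C(C)(C)C | intermediate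
7 | (2Z)-2-[(3E)-5-{[tert-butyl(dimethyl)silyl]oxy}-4-methylpent-3-en-1-yl]-3-iodoprop-2-en-1-ol | I/C=C(\CO)CC/C=C(\C)CO[Si](C)(C)C(C)(C)C | intermediate
8 | tert-butyl{[(2Z)-2-[(3E)-5-{[tert-butyl(dimethyl)silyl]oxy}-4-methylpent-3-en-1-yl]-3-iodoprop-2-en-1-yl]oxy}diphenylsilane | I/C=C(\CO[Si](c1ccccc1)(c1ccccc1)C(C)(C)C)CC/C=C(\C)CO[Si](C)(C)C(C)(C)C | intermediate
9 | but-2-yne-1,4-diol | OCC#CCO | starting material
10 | 4-[(4-methoxybenzyl)oxy]but-2-yn-1-ol | OCC#CCOCc1ccc(OC)cc1 | intermediate
11 | sodium 2,2-bis(2-methoxyethoxy)-3-{[(4-methoxybenzyl)oxy]methyl}-2,5-dihydro-1,2-oxaaluminol-2-uide (formed in the flask) | [Na+].COCCO[Al-]1(OCCOC)OCC=C1COCc1ccc(OC)cc1 | intermediate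
12 | (2Z)-3-iodo-4-[(4-methoxybenzyl)oxy]but-2-en-1-ol | OC/C=C(\I)COCc1ccc(OC)cc1 | intermediate
13 | (4-methylpent-3-en-1-yl)zinc bromide (formed in the flask) | Br[Zn]CCC=C(C)C | intermediate
14 | (2E)-3-{[(4-methoxybenzyl)oxy]methyl}-7-methylocta-2,6-dien-1-ol | OC/C=C(\CCC=C(C)C)COCc1ccc(OC)cc1 | intermediate
15 | 1-({[(2E)-4-bromo-2-(4-methylpent-3-en-1-yl)but-2-en-1-yl]oxy}methyl)-4-methoxybenzene | BrC/C=C(\CCC=C(C)C)COCc1ccc(OC)cc1 | intermediate
16 | alkenyllithium from 8 (Li in place of I, geometry retained; formed in the flask) | [Li]/C=C(\CO[Si](c1ccccc1)(c1ccccc1)C(C)(C)C)CC/C=C(\C)CO[Si](C)(C)C(C)(C)C | intermediate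
17 | alkenylzinc bromide from 8 (ZnBr in place of I, geometry retained; formed in the flask) | Br[Zn]/C=C(\CO[Si](c1ccccc1)(c1ccccc1)C(C)(C)C)CC/C=C(\C)CO[Si](C)(C)C(C)(C)C | intermediate
18 | tert-butyl{[(2E,6Z,9E)-6-{[(tert-butyldiphenylsilyl)oxy]methyl}-11-[(4-methoxybenzyl)oxy]-2-methyl-10-(4-methylpent-3-en-1-yl)undeca-2,6,9-trien-1-yl]oxy}dimethylsilane | COc1ccc(COC/C(CCC=C(C)C)=C/C/C=C(\CO[Si](c2ccccc2)(c2ccccc2)C(C)(C)C)CC/C=C(\C)CO[Si](C)(C)C(C)(C)C)cc1 | intermediate
19 | (2E,6Z,9E)-6-{[(tert-butyldiphenylsilyl)oxy]methyl}-11-[(4-methoxybenzyl)oxy]-2-methyl-10-(4-methylpent-3-en-1-yl)undeca-2,6,9-trien-1-ol | COc1ccc(COC/C(CCC=C(C)C)=C/C/C=C(\CO[Si](c2ccccc2)(c2ccccc2)C(C)(C)C)CC/C=C(\C)CO)cc1 | intermediate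
20 | (2E,6Z,9E)-1-bromo-6-{[(tert-butyldiphenylsilyl)oxy]methyl}-11-[(4-methoxybenzyl)oxy]-2-methyl-10-(4-methylpent-3-en-1-yl)undeca-2,6,9-triene | COc1ccc(COC/C(CCC=C(C)C)=C/C/C=C(\CO[Si](c2ccccc2)(c2ccccc2)C(C)(C)C)CC/C=C(\C)CBr)cc1 | intermediate
21 | but-2-yn-1-ol | CC#CCO | starting material
22 | sodium 2,2-bis(2-methoxyethoxy)-3-methyl-2,5-dihydro-1,2-oxaaluminol-2-uide (formed in the flask) | [Na+].COCCO[Al-]1(OCCOC)OCC=C1C | intermediate
23 | (2Z)-3-iodobut-2-en-1-ol | C/C(I)=C/CO | intermediate
24 | ethyl 3-iodopropanoate | CCOC(=O)CCI | starting material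
25 | (3-ethoxy-3-oxopropyl)zinc iodide (formed in the flask) | CCOC(=O)CC[Zn]I | intermediate
26 | ethyl (4Z)-6-hydroxy-4-methylhex-4-enoate | CCOC(=O)CC/C(C)=C\CO | intermediate
27 | ethyl (4Z)-6-bromo-4-methylhex-4-enoate | CCOC(=O)CC/C(C)=C\CBr | intermediate
28 | ethyl (4Z)-6-(benzenesulfonyl)-4-methylhex-4-enoate | CCOC(=O)CC/C(C)=C\CS(=O)(=O)c1ccccc1 | intermediate
29 | 6-lithio derivative of 28 (carbanion next to sulfur; formed in the flask) | CCOC(=O)CC/C(C)=C\C([Li])S(=O)(=O)c1ccccc1 | intermediate
30 | ethyl (4Z,8E,12Z,15E)-6-(benzenesulfonyl)-12-{[(tert-butyldiphenylsilyl)oxy]methyl}-17-[(4-methoxybenzyl)oxy]-4,8-dimethyl-16-(4-methylpent-3-en-1-yl)heptadeca-4,8,12,15-tetraenoate, racemic at C6 | COc1ccc(COC/C(CCC=C(C)C)=C/C/C=C(\CO[Si](c2ccccc2)(c2ccccc2)C(C)(C)C)CC/C=C(\C)CC(S(=O)(=O)c2ccccc2)/C=C(/C)CCC(=O)OCC)cc1 | intermediate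
31 | (4Z,8E,12Z,15E)-6-(benzenesulfonyl)-12-{[(tert-butyldiphenylsilyl)oxy]methyl}-17-[(4-methoxybenzyl)oxy]-4,8-dimethyl-16-(4-methylpent-3-en-1-yl)heptadeca-4,8,12,15-tetraenoic acid, racemic at C6 | COc1ccc(COC/C(CCC=C(C)C)=C/C/C=C(\CO[Si](c2ccccc2)(c2ccccc2)C(C)(C)C)CC/C=C(\C)CC(S(=O)(=O)c2ccccc2)/C=C(/C)CCC(=O)O)cc1 | intermediate
32 | (4Z,8E,12Z,15E)-12-{[(tert-butyldiphenylsilyl)oxy]methyl}-17-[(4-methoxybenzyl)oxy]-4,8-dimethyl-16-(4-methylpent-3-en-1-yl)heptadeca-4,8,12,15-tetraenoic acid | COc1ccc(COC/C(CCC=C(C)C)=C/C/C=C(\CO[Si](c2ccccc2)(c2ccccc2)C(C)(C)C)CC/C=C(\C)CC/C=C(/C)CCC(=O)O)cc1 | intermediate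
33 | (4Z,8E,12Z,15E)-12-{[(tert-butyldiphenylsilyl)oxy]methyl}-17-hydroxy-4,8-dimethyl-16-(4-methylpent-3-en-1-yl)heptadeca-4,8,12,15-tetraenoic acid | OC/C(CCC=C(C)C)=C/C/C=C(\CO[Si](c1ccccc1)(c1ccccc1)C(C)(C)C)CC/C=C(\C)CC/C=C(/C)CCC(=O)O | intermediate
34 | mixed anhydride of 33 with 2,4,6-trichlorobenzoic acid (formed in the flask) | OC/C(CCC=C(C)C)=C/C/C=C(\CO[Si](c1ccccc1)(c1ccccc1)C(C)(C)C)CC/C=C(\C)CC/C=C(/C)CCC(=O)OC(=O)c1c(Cl)cc(Cl)cc1Cl | intermediate
35 | (5Z,9E,13Z,16E)-13-{[(tert-butyldiphenylsilyl)oxy]methyl}-5,9-dimethyl-17-(4-methylpent-3-en-1-yl)oxacyclooctadeca-5,9,13,16-tetraen-2-one (18-membered lactone, achiral) | O=C1OC/C(CCC=C(C)C)=C/C/C=C(\CO[Si](c2ccccc2)(c2ccccc2)C(C)(C)C)CC/C=C(\C)CC/C=C(/C)CC1 | intermediate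
36 | O-boron ketene acetal of 35: the lactone enol oxygen bound to boron of the (4S,5S)-1,3-bis{[3,5-bis(trifluoromethyl)phenyl]sulfonyl}-4,5-diphenyl-1,3,2-diazaborolidine, C13 syn to O–B (formed in the flask) | O=S(=O)(c1cc(C(F)(F)F)cc(C(F)(F)F)c1)N1[C@@H](c2ccccc2)[C@H](c2ccccc2)N(S(=O)(=O)c2cc(C(F)(F)F)cc(C(F)(F)F)c2)B1O/C1=C\C/C(C)=C\CC/C(C)=C/CC/C(CO[Si](c2ccccc2)(c2ccccc2)C(C)(C)C)=C/C/C=C(\CCC=C(C)C)CO1 | intermediate
37 | (1S,3Z,7E,11Z,14S)-11-{[(tert-butyldiphenylsilyl)oxy]methyl}-3,7-dimethyl-14-(6-methylhepta-1,5-dien-2-yl)cyclotetradeca-3,7,11-triene-1-carboxylic acid | C=C(CCC=C(C)C)[C@H]1C/C=C(\CO[Si](c2ccccc2)(c2ccccc2)C(C)(C)C)CC/C=C(\C)CC/C=C(/C)C[C@@H]1C(=O)O | intermediate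
38 | 2-thioxopyridin-1(2H)-yl ester of acid 37 (formed in the flask) | C=C(CCC=C(C)C)[C@H]1C/C=C(\CO[Si](c2ccccc2)(c2ccccc2)C(C)(C)C)CC/C=C(\C)CC/C=C(/C)C[C@@H]1C(=O)On1ccccc1=S | intermediate
39 | tert-butyl{[(1Z,4R,7Z,11E)-7,11-dimethyl-4-(6-methylhepta-1,5-dien-2-yl)cyclotetradeca-1,7,11-trien-1-yl]methoxy}diphenylsilane | C=C(CCC=C(C)C)[C@H]1C/C=C(\CO[Si](c2ccccc2)(c2ccccc2)C(C)(C)C)CC/C=C(\C)CC/C=C(/C)CC1 | intermediate
40 | [(1Z,4R,7Z,11E)-7,11-dimethyl-4-(6-methylhepta-1,5-dien-2-yl)cyclotetradeca-1,7,11-trien-1-yl]methanol | C=C(CCC=C(C)C)[C@H]1C/C=C(\CO)CC/C=C(\C)CC/C=C(/C)CC1 | target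

## Step count and risks

Total: 23 steps. Longest linear sequence: 15 steps (steps 1–4, 9–11, 16–23; the branch through steps 5–8 is equally long, and the branch through steps 12–15 is shorter).

**Step 21 (key step).** Most likely failure: enolisation of the lactone by the bulky boron bromide is slow or gives a mixture of ketene acetal geometries, so the rearrangement stalls or facial selectivity erodes. A change of enolate geometry alone would alter only C14, which is later removed. Fallback: from 35, form the trimethylsilyl ketene acetal F1 (KN(SiMe3)2, Me3SiCl, THF, −78 °C) and let it rearrange on warming in the ordinary, non-enantioselective Ireland–Claisen ring contraction to the racemic acid F2. Acid F2 is then resolved by preparative chromatography on a chiral stationary phase, and the route resumes at 37.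

**Step 9.** Most likely failure: migration of the TBDPS group from oxygen to the neighbouring lithiated carbon before transmetalation, or coupling at the substituted allyl terminus. Fallback: from 8, Miyaura borylation (bis(pinacolato)diboron, Pd(dppf)Cl2, KOPh, toluene, 50 °C) gives the alkenyl pinacol boronate F3 without any organolithium. Suzuki–Miyaura coupling of F3 with 15 (Pd(PPh3)4, aqueous K3PO4, THF) returns to 18.

**Step 3.** Most likely failure: the functionalised Grignard reagent deprotonates the alkyne C–H or adds sluggishly, so that carbomagnesiation is incomplete and the two-step bromide is wasted. Fallback, setting out from 3 (through 5) and 15 and returning at 18, bypassing steps 3, 4 and 9: Grignard reagent 5 is acylated with 2-[(tert-butyldiphenylsilyl)oxy]-N-methoxy-N-methylacetamide F4 to give the α-silyloxy ketone F5. Bromide 15 alkylates methylenetriphenylphosphorane to give the homoallylic phosphonium bromide F6, which NaN(SiMe3)2 converts into the ylide F7. Wittig reaction of F7 with F5 relies on the known preference of α-alkoxy ketones to place the new chain cis to the oxygenated carbon and gives 18.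

**Step 18.** Most likely failure: the lithium carboxylate formed in the flask aggregates with borane and hydride, so palladium turnover stalls and the long-lived allyl intermediate loses positional or geometric integrity. Fallback: run the same palladium/hydride reduction on ester 30 with enough LiBHEt3 to reduce the ester too, giving the C17 primary alcohol F8. Alcohol F8 is oxidised with Dess–Martin periodinane to the aldehyde F9 and then with NaClO2/NaH2PO4/2-methylbut-2-ene to 32, where the route resumes.

## Further compounds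

F1 | step 21 | trimethylsilyl ketene acetal of lactone 35 (enol ether geometry not controlled) | C[Si](C)(C)OC1=CC/C(C)=C\CC/C(C)=C/CC/C(CO[Si](c2ccccc2)(c2ccccc2)C(C)(C)C)=C/C/C=C(\CCC=C(C)C)CO1
F2 | step 21 | racemic 11-{[(tert-butyldiphenylsilyl)oxy]methyl}-3,7-dimethyl-14-(6-methylhepta-1,5-dien-2-yl)cyclotetradeca-3,7,11-triene-1-carboxylic acid (3Z,7E,11Z; racemate of 37) | C=C(CCC=C(C)C)C1C/C=C(\CO[Si](c2ccccc2)(c2ccccc2)C(C)(C)C)CC/C=C(\C)CC/C=C(/C)CC1C(=O)O
F3 | step 9 | alkenyl pinacol boronate from 8 (Bpin in place of I, geometry retained) | CC1(C)OB(/C=C(\CO[Si](c2ccccc2)(c2ccccc2)C(C)(C)C)CC/C=C(\C)CO[Si](C)(C)C(C)(C)C)OC1(C)C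
F4 | step 3 | 2-[(tert-butyldiphenylsilyl)oxy]-N-methoxy-N-methylacetamide | CON(C)C(=O)CO[Si](c1ccccc1)(c1ccccc1)C(C)(C)C
F5 | step 3 | (5E)-7-[(tert-butyldimethylsilyl)oxy]-1-[(tert-butyldiphenylsilyl)oxy]-6-methylhept-5-en-2-one | O=C(CO[Si](c1ccccc1)(c1ccccc1)C(C)(C)C)CC/C=C(\C)CO[Si](C)(C)C(C)(C)C
F6 | step 3 | [(3E)-5-[(4-methoxybenzyl)oxy]-4-(4-methylpent-3-en-1-yl)pent-3-en-1-yl]triphenylphosphonium bromide | [Br-].COc1ccc(COC/C(CCC=C(C)C)=C/CC[P+](c2ccccc2)(c2ccccc2)c2ccccc2)cc1
F7 | step 3 | ylide from F6: [(3E)-5-[(4-methoxybenzyl)oxy]-4-(4-methylpent-3-en-1-yl)pent-3-en-1-ylidene]triphenylphosphorane | COc1ccc(COC/C(CCC=C(C)C)=C/CC=P(c2ccccc2)(c2ccccc2)c2ccccc2)cc1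
F8 | step 18 | (4Z,8E,12Z,15E)-12-{[(tert-butyldiphenylsilyl)oxy]methyl}-17-[(4-methoxybenzyl)oxy]-4,8-dimethyl-16-(4-methylpent-3-en-1-yl)heptadeca-4,8,12,15-tetraen-1-ol | COc1ccc(COC/C(CCC=C(C)C)=C/C/C=C(\CO[Si](c2ccccc2)(c2ccccc2)C(C)(C)C)CC/C=C(\C)CC/C=C(/C)CCCO)cc1
F9 | step 18 | (4Z,8E,12Z,15E)-12-{[(tert-butyldiphenylsilyl)oxy]methyl}-17-[(4-methoxybenzyl)oxy]-4,8-dimethyl-16-(4-methylpent-3-en-1-yl)heptadeca-4,8,12,15-tetraenal | COc1ccc(COC/C(CCC=C(C)C)=C/C/C=C(\CO[Si](c2ccccc2)(c2ccccc2)C(C)(C)C)CC/C=C(\C)CC/C=C(/C)CCC=O)cc1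
A1 | alternative 1 | 14-membered (3Z,7E,11Z)-triene with a pinacol boronate on C1 (R) and a TBS-protected hydroxymethyl group on C4 | CC1(C)OB(OC1(C)C)[C@H]2C/C=C(\CO[Si](C)(C)C(C)(C)C)CC/C=C(\C)CC/C=C(/C)CC2
A2 | alternative 2 | methyl ester of the 14-membered (Z)-enoate, carboxylate on C4 cis to C2, side chain on C1 (R) | C=C(CCC=C(C)C)[C@H]1C/C=C(\C(=O)OC)CC/C=C(\C)CC/C=C(/C)CC1
A3 | alternative 3 | 14-membered carbocycle with a phenylsulfonyl group on C9 (epimer mixture), TBS ether on the C4 hydroxymethyl group, side chain on C1 (R) | C=C(CCC=C(C)C)[C@H]1C/C=C(\CO[Si](C)(C)C(C)(C)C)CC/C=C(\C)C(S(=O)(=O)c2ccccc2)C/C=C(/C)CC1
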